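**Plan**

- Retrosynthesis: the four phenols are masked as methyl ethers and the two aryl–carbonyl bonds are cut first (twofold Friedel–Crafts acylation of 1,3-dimethoxybenzene). The C2–phenyl and C4–phenyl bonds are cut last, leading back to a cis-cyclobutane-1,3-dicarboxylic half-ester whose C3 carboxyl is an 8-aminoquinoline amide.
- Forward: no ring is formed. The purchased four-membered ring is desymmetrised (anhydride, half-ester, amide), phenylated at C2 and C4 in one operation, the amide is exchanged for an ester, and the two resorcinol-derived rings are attached at the end.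
- Enabling feature: C2 and C4 are both β to the carboxyl carbon on C3 and hold their phenyl groups on the same face of the cyclobutane, which is the pattern that delivery from a single amide on C3 produces.
- Stereochemistry: the cis-2,4-diphenyl relationship comes from the amide-directed C–H phenylation. C1 and C3 are enolisable and are equilibrated with base to the all-trans arrangement (each carbonyl group trans to both phenyl groups).

Key step: step 3

Remark: the target has mirror planes through C1/C3 and through C2/C4 and is therefore achiral, so its stereodescriptors express relative configuration only; the monophenylated intermediate of the key step is racemic. Ring numbering throughout: C1 and C3 carry the carbonyl groups, C2 and C4 the phenyl groups.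

**Route**

Step 1
Reactants: 1 cis-cyclobutane-1,3-dicarboxylic acid
Product: 3 cis-3-(methoxycarbonyl)cyclobutane-1-carboxylic acid, via bicyclic anhydride 2 (not isolated)
Conditions: Ac2O, 140 °C; evaporate; MeOH, 65 °C
Reagents that add atoms: methanol, CO
Why: Dehydration of the cis-1,3-diacid to its bridged cyclic anhydride and ring-opening alcoholysis with methanol (desymmetrising anhydride methanolysis) free one carboxyl group and esterify the other; only the cis diacid can form the anhydride and it can open only to the cis half-ester, so the relative configuration is carried through untouched.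

Step 2
Reactants: 3 cis-3-(methoxycarbonyl)cyclobutane-1-carboxylic acid; 4 8-aminoquinoline
Product: 5 methyl cis-3-(quinolin-8-ylcarbamoyl)cyclobutane-1-carboxylate
Conditions: EDC·HCl, DMAP (cat.), CH2Cl2, 0 °C to rt
Reagents that add atoms: none
Why: Carbodiimide-mediated amide coupling with DMAP as acyl-transfer catalyst acylates the weakly nucleophilic aromatic amine under near-neutral conditions that neither cleave the methyl ester nor disturb the cis relationship between C1 and C3.

Step 3
Reactants: 5 methyl cis-3-(quinolin-8-ylcarbamoyl)cyclobutane-1-carboxylate; 6 iodobenzene (two equivalents are incorporated)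
Product: 8 methyl all-cis-2,4-diphenyl-3-(quinolin-8-ylcarbamoyl)cyclobutane-1-carboxylate, via monophenyl amide 7 (not isolated)
Conditions: Pd(OAc)2 (10 mol %), AgOAc (3 equiv), PhI (6 equiv), toluene, 110 °C, sealed tube
Reagents that add atoms: iodobenzene (the second phenyl group comes from a second equivalent of 6), Ic1ccccc1
Why: The deprotonated amide nitrogen and the quinoline nitrogen bind divalent palladium and hold it over the amide face of the ring, where acetate-assisted concerted metalation–deprotonation of the cis C2–H bond gives a five-membered palladacycle; oxidative addition of iodobenzene, which raises the metal to tetravalent palladium, and C–C reductive elimination with retention then attach phenyl cis to the amide, AgOAc taking up iodide and returning Pd(OAc)2, and the same cycle on C4 of 7 with a second molecule of iodobenzene completes the sequence. The closest known reaction type is the 8-aminoquinoline-directed β-methylene C(sp3)–H arylation of cyclobutanecarboxamides with aryl iodides, which is known to proceed to all-cis 2,4-diarylated products. No ring is closed: two C(sp3)–C(sp2) bonds are made on the intact four-membered ring. The new stereocentres C2 and C4 are controlled by the configuration of the amide-bearing C3, because the rigid N,N-chelate can reach only the hydrogen atoms on its own face, so both phenyl groups end up cis to the amide and hence cis to each other, while C1 stays as it is until step 5. The step needs β-site selectivity, single-face delivery and complete double arylation; C2 and C4 are the only β-carbons and are related by the mirror plane through C1 and C3, and the excess of iodobenzene and AgOAc at 110 °C is there to drive the more hindered second coupling.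

Step 4
Reactants: 8 methyl all-cis-2,4-diphenyl-3-(quinolin-8-ylcarbamoyl)cyclobutane-1-carboxylate
Product: 9 methyl all-cis-3-[(tert-butoxycarbonyl)(quinolin-8-yl)carbamoyl]-2,4-diphenylcyclobutane-1-carboxylate
Conditions: Boc2O (4 equiv), DMAP (0.5 equiv), MeCN, 60 °C
Reagents that add atoms: di-tert-butyl dicarbonate, CC(C)(C)OC(=O)OC(=O)OC(C)(C)C
Why: DMAP-catalysed N-tert-butoxycarbonylation of the secondary amide (Boc activation) twists the amide out of conjugation and turns the quinolinylamine into a carbamate leaving group for the cleavage in step 5, while the ester is inert and any inversion at the now more acidic C3 would be levelled in that same step.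

Step 5
Reactants: 9 methyl all-cis-3-[(tert-butoxycarbonyl)(quinolin-8-yl)carbamoyl]-2,4-diphenylcyclobutane-1-carboxylate
Product: 12 dimethyl (1α,2β,3α,4β)-2,4-diphenylcyclobutane-1,3-dicarboxylate, via all-cis diester 10 (not isolated), via mono-inverted diester 11 (not isolated)
Conditions: NaOMe (3 equiv), MeOH/THF, 0 °C to rt, then 65 °C; AcOH quench
Reagents that add atoms: methanol (delivered as NaOMe), CO
Why: Methoxide cleaves the Boc-activated amide by nucleophilic acyl substitution (methanolysis of an N-acyl carbamate) to diester 10, and on heating both ester-bearing carbons equilibrate through their enolates (base-mediated epimerisation, first to 11) to the thermodynamically favoured isomer in which every vicinal pair is trans and all four substituents can be pseudo-equatorial, the non-enolisable phenyl-bearing C2 and C4 keeping the cis relationship set in step 3.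

Step 6
Reactants: 12 dimethyl (1α,2β,3α,4β)-2,4-diphenylcyclobutane-1,3-dicarboxylate
Product: 13 (1α,2β,3α,4β)-2,4-diphenylcyclobutane-1,3-dicarboxylic acid
Conditions: LiOH·H2O (6 equiv), THF/MeOH/H2O, 60 °C; then 1 M HCl
Reagents that add atoms: lithium hydroxide, [Li+].[OH-]
Why: Ester saponification and acidification give the diacid, and because the all-trans arrangement is already the thermodynamic one the basic medium cannot erode the configuration at C1 and C3.

Step 7
Reactants: 13 (1α,2β,3α,4β)-2,4-diphenylcyclobutane-1,3-dicarboxylic acid; 14 1,3-dimethoxybenzene (two equivalents are incorporated)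
Product: 16 [(1α,2β,3α,4β)-2,4-diphenylcyclobutane-1,3-diyl]bis[(2,4-dimethoxyphenyl)methanone], via bis(acid chloride) 15 (not isolated)
Conditions: (COCl)2 (3 equiv), DMF (cat.), CH2Cl2, 0 °C to rt; evaporate; 14 (4 equiv), AlCl3 (3 equiv), CH2Cl2, 0 °C to rt; aq. HCl
Reagents that add atoms: 1,3-dimethoxybenzene (the second aryl group comes from a second equivalent of 14), COc1cccc(OC)c1
Why: Conversion to the bis(acid chloride) with oxalyl chloride and catalytic DMF and twofold Friedel–Crafts acylation of the electron-rich arene at C4 (para to one methoxy group, ortho to the other, the position between the two being blocked sterically) form both aryl ketones, one molecule of 14 being consumed at each acyl chloride; the trans relationship of each acyl group to its neighbouring phenyl rings disfavours intramolecular acylation, and enolisation at C1 or C3 can only return the all-trans isomer.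

Step 8
Reactants: 16 [(1α,2β,3α,4β)-2,4-diphenylcyclobutane-1,3-diyl]bis[(2,4-dimethoxyphenyl)methanone]
Product: 17 [(1α,2β,3α,4β)-2,4-diphenylcyclobutane-1,3-diyl]bis[(2,4-dihydroxyphenyl)methanone] (CNP0398987.1)
Conditions: BBr3 (10 equiv), CH2Cl2, −78 °C to rt; then H2O, 0 °C
Reagents that add atoms: none
Why: BBr3 cleavage of aryl methyl ethers (boron coordination, then bromide attack at methyl) liberates the four phenols, the ortho ethers being assisted by chelation to the ketone, and leaves the ketones, the cyclobutane and the thermodynamically settled all-trans configuration unchanged.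

**Compound list**

1 | cis-cyclobutane-1,3-dicarboxylic acid | OC(=O)[C@H]1C[C@@H](C(=O)O)C1 | starting material
2 | 3-oxabicyclo[3.1.1]heptane-2,4-dione (bridged anhydride of 1) | O=C1OC(=O)[C@H]2C[C@@H]1C2 | intermediate (not isolated)
3 | cis-3-(methoxycarbonyl)cyclobutane-1-carboxylic acid | COC(=O)[C@@H]1C[C@H](C(=O)O)C1 | intermediate
4 | 8-aminoquinoline | Nc1cccc2cccnc12 | starting material
5 | methyl cis-3-(quinolin-8-ylcarbamoyl)cyclobutane-1-carboxylate | COC(=O)[C@@H]1C[C@H](C(=O)Nc2cccc3cccnc23)C1 | intermediate
6 | iodobenzene | Ic1ccccc1 | starting material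
7 | methyl (1α,2α,3α)-2-phenyl-3-(quinolin-8-ylcarbamoyl)cyclobutane-1-carboxylate (all-cis, racemic) | COC(=O)[C@@H]1[C@H](c2ccccc2)[C@H](C(=O)Nc2cccc3cccnc23)C1 | intermediate (not isolated)
8 | methyl (1α,2α,3α,4α)-2,4-diphenyl-3-(quinolin-8-ylcarbamoyl)cyclobutane-1-carboxylate (all-cis) | COC(=O)[C@@H]1[C@H](c2ccccc2)[C@H](C(=O)Nc2cccc3cccnc23)[C@@H]1c1ccccc1 | intermediate
9 | methyl (1α,2α,3α,4α)-3-[(tert-butoxycarbonyl)(quinolin-8-yl)carbamoyl]-2,4-diphenylcyclobutane-1-carboxylate (all-cis) | COC(=O)[C@@H]1[C@H](c2ccccc2)[C@H](C(=O)N(C(=O)OC(C)(C)C)c2cccc3cccnc23)[C@@H]1c1ccccc1 | intermediate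
10 | dimethyl (1α,2α,3α,4α)-2,4-diphenylcyclobutane-1,3-dicarboxylate (all-cis) | COC(=O)[C@@H]1[C@H](c2ccccc2)[C@H](C(=O)OC)[C@@H]1c1ccccc1 | intermediate (not isolated)
11 | dimethyl (1α,2β,3β,4β)-2,4-diphenylcyclobutane-1,3-dicarboxylate (C1 ester trans, C3 ester cis to both phenyl groups) | COC(=O)[C@H]1[C@H](c2ccccc2)[C@H](C(=O)OC)[C@@H]1c1ccccc1 | intermediate (not isolated)
12 | dimethyl (1α,2β,3α,4β)-2,4-diphenylcyclobutane-1,3-dicarboxylate (all-trans) | COC(=O)[C@H]1[C@H](c2ccccc2)[C@@H](C(=O)OC)[C@@H]1c1ccccc1 | intermediate
13 | (1α,2β,3α,4β)-2,4-diphenylcyclobutane-1,3-dicarboxylic acid (all-trans) | OC(=O)[C@H]1[C@H](c2ccccc2)[C@@H](C(=O)O)[C@@H]1c1ccccc1 | intermediate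
14 | 1,3-dimethoxybenzene | COc1cccc(OC)c1 | starting material
15 | (1α,2β,3α,4β)-2,4-diphenylcyclobutane-1,3-dicarbonyl dichloride | O=C(Cl)[C@H]1[C@H](c2ccccc2)[C@@H](C(=O)Cl)[C@@H]1c1ccccc1 | intermediate (not isolated)
16 | [(1α,2β,3α,4β)-2,4-diphenylcyclobutane-1,3-diyl]bis[(2,4-dimethoxyphenyl)methanone] | O=C(c1ccc(OC)cc1OC)[C@H]1[C@H](c2ccccc2)[C@@H](C(=O)c2ccc(OC)cc2OC)[C@@H]1c1ccccc1 | intermediate
17 | [(1α,2β,3α,4β)-2,4-diphenylcyclobutane-1,3-diyl]bis[(2,4-dihydroxyphenyl)methanone] | O=C(c1ccc(O)cc1O)[C@H]1[C@H](c2ccccc2)[C@@H](C(=O)c2ccc(O)cc2O)[C@@H]1c1ccccc1 | target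

**Step count and risks**

Total step count: 8. Longest linear sequence: 8 steps (1 to 17); compounds 4, 6 and 14 are purchased.

Steps most likely to fail:

1. Step 3. The first phenylation leaves three cis substituents on the ring, and the second cyclopalladation must take place on that crowded face. The process may stall at monoarylation or lose the catalyst to palladium black before the second coupling is complete.
   Fallback (sets out from 5, comes back at 11): the arylation is run stepwise with a stereochemical correction in between. With PhI limited to about 1.5 equiv under Pd(OAc)2, Ag2CO3 and pivalic acid in (CF3)2CHOH at 90 °C, the reaction is stopped at the monophenyl amide 7, which is now isolated. NaOMe in MeOH inverts the ester-bearing C1 and should give methyl (1α,2β,3β)-2-phenyl-3-(quinolin-8-ylcarbamoyl)cyclobutane-1-carboxylate F1, in which the ester no longer crowds the amide face. A second Pd(OAc)2/AgOAc phenylation, directed by the same C3 amide to the remaining cis C4–H, should then give methyl (1α,2β,3β,4β)-2,4-diphenyl-3-(quinolin-8-ylcarbamoyl)cyclobutane-1-carboxylate F2. Boc2O/DMAP converts it into its N-Boc derivative F3, and NaOMe in MeOH as in step 5 cleaves this to diester 11, which the same flask carries on to 12.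

2. Step 5. Methoxide may attack the carbamate carbonyl instead of the shielded acyl carbon, which only strips the Boc group and returns the secondary amide, or the equilibration may stop short of the all-trans isomer.
   Fallback (sets out from 9, comes back at 10): LiOH and H2O2 in THF/H2O at 0 °C to rt, followed by Na2SO3, cleave the activated amide through the small hydroperoxide anion and saponify the ester. This should give (1α,2α,3α,4α)-2,4-diphenylcyclobutane-1,3-dicarboxylic acid F4; partial inversion at C1 would be of no consequence. MeI and K2CO3 in DMF re-esterify it to the all-cis diester 10, now isolated, which NaOMe in MeOH at 65 °C equilibrates through 11 to 12 with no amide cleavage competing.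

3. Step 7. On activation the cis-disposed carboxyl groups may close to a bridged anhydride so that only one acyl group is transferred. AlCl3 may also cleave the ortho ethers prematurely, or the second acylation may lag behind the first.
   Fallback (sets out from 12, comes back at 16): the aryl ketones are made by nucleophilic aryl addition instead of electrophilic aromatic substitution, bypassing 13 and 15. MeNHOMe·HCl and iPrMgCl in THF at −20 to 0 °C convert diester 12 into (1α,2β,3α,4β)-N1,N3-dimethoxy-N1,N3-dimethyl-2,4-diphenylcyclobutane-1,3-dicarboxamide F5. Commercial 2,4-dimethoxyphenylmagnesium bromide in THF at 0 °C to rt (Weinreb ketone synthesis) should then give 16. If enolisation along the way inverts C1 or C3, brief treatment of the diketone with DBU in CH2Cl2 returns the all-trans isomer.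

**Further compounds**

F1 | step 3 | methyl (1α,2β,3β)-2-phenyl-3-(quinolin-8-ylcarbamoyl)cyclobutane-1-carboxylate (racemic; ester trans to phenyl and amide) | COC(=O)[C@H]1[C@H](c2ccccc2)[C@H](C(=O)Nc2cccc3cccnc23)C1
F2 | step 3 | methyl (1α,2β,3β,4β)-2,4-diphenyl-3-(quinolin-8-ylcarbamoyl)cyclobutane-1-carboxylate (1-epimer of 8) | COC(=O)[C@H]1[C@H](c2ccccc2)[C@H](C(=O)Nc2cccc3cccnc23)[C@@H]1c1ccccc1
F3 | step 3 | methyl (1α,2β,3β,4β)-3-[(tert-butoxycarbonyl)(quinolin-8-yl)carbamoyl]-2,4-diphenylcyclobutane-1-carboxylate | COC(=O)[C@H]1[C@H](c2ccccc2)[C@H](C(=O)N(C(=O)OC(C)(C)C)c2cccc3cccnc23)[C@@H]1c1ccccc1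
F4 | step 5 | (1α,2α,3α,4α)-2,4-diphenylcyclobutane-1,3-dicarboxylic acid (all-cis) | OC(=O)[C@@H]1[C@H](c2ccccc2)[C@H](C(=O)O)[C@@H]1c1ccccc1
F5 | step 7 | (1α,2β,3α,4β)-N1,N3-dimethoxy-N1,N3-dimethyl-2,4-diphenylcyclobutane-1,3-dicarboxamide | CON(C)C(=O)[C@H]1[C@H](c2ccccc2)[C@@H](C(=O)N(C)OC)[C@@H]1c1ccccc1
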